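Ring B is disconnected at C6–C7 and C8–C9. The C7–C8 unit, carrying the future isopropylidene as an isopropenyl group and the C8 oxygen as a boronate, is an alkynylboronate; the other four ring-B carbons (C6, C5, C10, C9) are a cyclobutanone fused to ring A, made by dichloroketene cycloaddition to a 1-methylcyclohexene whose C3 and C4 stereocentres come from one asymmetric hydroboration. Zerovalent nickel inserts the alkyne into the C9–C6 bond, closing ring B beside the quaternary C5 that forbids a diene route. The step exploits the enolised 1,2-dione of ring B: C9=O is the cyclobutanone carbonyl, and oxidation of C8–B releases the diosphenol and the C7 isopropylidene.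

Key step: step 10

Remarks
- Locants follow the eremophilane skeleton: C3 carries the ester oxygen, C4 and C5 the methyl groups, C6 is the ring-B methylene, C7 bears the three-carbon unit, C8 is the ketone carbon, C9 the enol carbon, C10 the ring-fusion carbon, C1 and C2 the ring-A methylenes. The target is (3R,4R,5R).
- Assumption: the borane from (−)-α-pinene is taken to deliver the (1R,2R)-alcohol from diene 4, by analogy with the known sense of induction of this reagent class on 1-methylcycloalkenes.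

Step 1
Reactants: 1 2-methylcyclohex-2-en-1-one
Product: 3 6-methylcyclohexa-1,5-dien-1-yl trifluoromethanesulfonate, via lithium dienolate 2 (not isolated)
Conditions: LiN(iPr)2, THF, −78 °C; then PhNTf2, −78 °C → 0 °C
Reagents that add atoms: N-phenylbis(trifluoromethanesulfonimide), O=S(=O)(N(c1ccccc1)S(=O)(=O)C(F)(F)F)C(F)(F)F
Why: Kinetic deprotonation at the α′ methylene gives the cross-conjugated dienolate, and its O-sulfonylation (enol triflate formation) fixes the 1,3-diene; no stereocentre is involved.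

Step 2
Reactants: 3 6-methylcyclohexa-1,5-dien-1-yl trifluoromethanesulfonate
Product: 4 2,3-dimethylcyclohexa-1,3-diene
Conditions: MeMgBr, Fe(acac)3 (5 mol %), THF/NMP, −30 °C → 0 °C
Reagents that add atoms: methylmagnesium bromide, C[Mg]Br
Why: Iron-catalysed Kumada-type cross-coupling of an alkenyl triflate with a methyl Grignard reagent should give the achiral, symmetric diene.

Step 3
Reactants: 4 2,3-dimethylcyclohexa-1,3-diene
Product: 6 (1R,2R)-2,3-dimethylcyclohex-3-en-1-ol, via dialkylborane 5 (not isolated)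
Conditions: monoisopinocampheylborane from (−)-α-pinene (1.0 equiv, preformed solution), Et2O, −25 °C; then NaOH, H2O2, THF/H2O, 0 °C → 25 °C
Reagents that add atoms: hydrogen peroxide, OO
Why: Asymmetric hydroboration–oxidation: syn addition of H–B to one trisubstituted double bond, boron at the unsubstituted terminus, gives the trans alcohol after oxidation with retention, and the terpene-derived borane selects the alkene face and so sets both stereocentres (the only reagent-controlled event of the route).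

Step 4
Reactants: 7 tert-butyldimethyl(prop-2-yn-1-yloxy)silane
Product: 9 4-[(tert-butyldimethylsilyl)oxy]but-2-ynoic acid, via lithium acetylide 8 (not isolated)
Conditions: n-BuLi, THF, −78 °C; CO2 (gas), −78 °C → 0 °C; 1 M HCl to pH 3, 0 °C
Reagents that add atoms: carbon dioxide, O=C=O
Why: Carboxylation of a lithium acetylide with CO2; brief cold acidification should leave the primary silyl ether intact.

Step 5
Reactants: 6 (1R,2R)-2,3-dimethylcyclohex-3-en-1-ol; 9 4-[(tert-butyldimethylsilyl)oxy]but-2-ynoic acid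
Product: 10 (1R,2R)-2,3-dimethylcyclohex-3-en-1-yl 4-[(tert-butyldimethylsilyl)oxy]but-2-ynoate
Conditions: DCC, DMAP (5 mol %), CH2Cl2, −20 °C → 0 °C
Reagents that add atoms: none
Why: Steglich esterification leaves the carbinol C–O bond intact, so C3 keeps its configuration; low temperature and little DMAP should suppress amine addition to the ynoate.

Step 6
Reactants: 10 (1R,2R)-2,3-dimethylcyclohex-3-en-1-yl 4-[(tert-butyldimethylsilyl)oxy]but-2-ynoate
Product: 12 (1R,2R)-2,3-dimethylcyclohex-3-en-1-yl (2Z)-4-[(tert-butyldimethylsilyl)oxy]-3-methylbut-2-enoate, via lithium alkenyl(methyl)cuprate 11 (not isolated)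
Conditions: Me2CuLi (from CuI and MeLi), THF, −78 °C; MeOH, −78 °C; aqueous NH4Cl
Reagents that add atoms: lithium dimethylcuprate, [Li+].C[Cu-]C
Why: Conjugate syn-carbocupration of the ynoate puts copper and the new methyl cis, and protonation at −78 °C with retention should give the Z-enoate (CH2OSi cis to the ester carbonyl).

Step 7
Reactants: 12 (1R,2R)-2,3-dimethylcyclohex-3-en-1-yl (2Z)-4-[(tert-butyldimethylsilyl)oxy]-3-methylbut-2-enoate
Product: 13 (1R,2R,3R,6S)-8,8-dichloro-1,2-dimethyl-7-oxobicyclo[4.2.0]octan-3-yl (2Z)-4-[(tert-butyldimethylsilyl)oxy]-3-methylbut-2-enoate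
Conditions: Cl3CCOCl, Zn–Cu couple, Et2O/DME, 25 °C, ultrasound
Reagents that add atoms: trichloroacetyl chloride, ClC(Cl)(Cl)C(Cl)=O
Why: Ketene–alkene [2+2] cycloaddition: the ketene carbonyl carbon bonds to the less substituted C10 and the CCl2 carbon to C5, suprafacially (cis ring fusion), and approach anti to the allylic C4 methyl (pseudoaxial to avoid A(1,2) strain with the C5 methyl) should set the quaternary C5 with its methyl cis to the C4 methyl; the electron-poor enoate should not react.

Step 8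
Reactants: 13 (1R,2R,3R,6S)-8,8-dichloro-1,2-dimethyl-7-oxobicyclo[4.2.0]octan-3-yl (2Z)-4-[(tert-butyldimethylsilyl)oxy]-3-methylbut-2-enoate
Product: 14 (1R,2R,3R,6S)-1,2-dimethyl-7-oxobicyclo[4.2.0]octan-3-yl (2Z)-4-[(tert-butyldimethylsilyl)oxy]-3-methylbut-2-enoate
Conditions: Zn dust, NH4Cl, MeOH, 25 °C
Reagents that add atoms: none
Why: Zinc reduces both α-chlorines through the zinc enolate (reductive dehalogenation of an α,α-dichloroketone) without touching a stereocentre, the ester or the silyl ether.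

Step 9
Reactants: 15 2-methylbut-1-en-3-yne
Product: 18 4,4,5,5-tetramethyl-2-(3-methylbut-3-en-1-yn-1-yl)-1,3,2-dioxaborolane, via lithium acetylide 16 (not isolated), via lithium alkynyl(isopropoxy)borate 17 (not isolated)
Conditions: n-BuLi, THF, −78 °C; 2-isopropoxy-4,4,5,5-tetramethyl-1,3,2-dioxaborolane, −78 °C; HCl in Et2O, −78 °C → 25 °C
Reagents that add atoms: 2-isopropoxy-4,4,5,5-tetramethyl-1,3,2-dioxaborolane, CC(C)OB1OC(C)(C)C(C)(C)O1
Why: Borylation of a lithium acetylide with an alkoxyboronate, followed by acid-induced loss of isopropanol from the ate complex, is the standard route to alkynyl pinacol boronates.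

Step 10
Reactants: 14 (1R,2R,3R,6S)-1,2-dimethyl-7-oxobicyclo[4.2.0]octan-3-yl (2Z)-4-[(tert-butyldimethylsilyl)oxy]-3-methylbut-2-enoate; 18 4,4,5,5-tetramethyl-2-(3-methylbut-3-en-1-yn-1-yl)-1,3,2-dioxaborolane
Product: 19 (4aR,5R,6R,8aS)-4a,5-dimethyl-1-oxo-3-(prop-1-en-2-yl)-2-(4,4,5,5-tetramethyl-1,3,2-dioxaborolan-2-yl)-1,4,4a,5,6,7,8,8a-octahydronaphthalen-6-yl (2Z)-4-[(tert-butyldimethylsilyl)oxy]-3-methylbut-2-enoate
Conditions: Ni(cod)2 (10 mol %), PCy3 (20 mol %), toluene, 90 °C, slow addition of 18 (1.5 equiv)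
Reagents that add atoms: none
Why: Zerovalent nickel couples the C9 carbonyl of 14 and the alkyne of 18 oxidatively to an oxanickelacyclopentene (C8–C9 bond), strain-driven β-carbon elimination then cleaves the C9–C6 bond of the four-membered ring to give a seven-membered nickelacycle, and C(sp3)–C(sp2) reductive elimination forms C6–C7 and releases the enone. The closest known reaction is the nickel-catalysed intermolecular insertion of internal alkynes into cyclobutanones (formal [4+2] with C–C cleavage). Ring B is closed not by cyclisation of a chain but by two-carbon ring expansion of the cyclobutanone, the reductive elimination from the nickelacycle being the ring-closing event. No stereocentre is created: the quaternary C5 set in step 7 is untouched, and the C10 hydrogen, α to the ketone, is lost later when the diosphenol forms. Two selectivities are needed: cleavage of C9–C6 rather than C9–C10, expected because the primary C6 migrates to nickel more readily than the ring-fusion carbon and gives an alkylnickel without β-hydrogen (C5 is quaternary); and the alkyne orientation that puts C8 on the carbonyl carbon, expected from η3-coordination of the conjugated isopropenyl group, which holds C7 on nickel, and from the boron acceptor, which makes C8 the nucleophilic alkyne carbon, while the bulk of the boronate works against it and is the main risk.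

Step 11
Reactants: 19 (4aR,5R,6R,8aS)-4a,5-dimethyl-1-oxo-3-(prop-1-en-2-yl)-2-(4,4,5,5-tetramethyl-1,3,2-dioxaborolan-2-yl)-1,4,4a,5,6,7,8,8a-octahydronaphthalen-6-yl (2Z)-4-[(tert-butyldimethylsilyl)oxy]-3-methylbut-2-enoate
Product: 20 (4aR,5R,6R,8aS)-4a,5-dimethyl-1-oxo-3-(prop-1-en-2-yl)-2-(4,4,5,5-tetramethyl-1,3,2-dioxaborolan-2-yl)-1,4,4a,5,6,7,8,8a-octahydronaphthalen-6-yl (2Z)-4-hydroxy-3-methylbut-2-enoate
Conditions: HF·pyridine, excess pyridine, THF, 0 °C
Reagents that add atoms: none
Why: Fluoride cleaves the primary silyl ether, and pyridine buffering keeps the medium near neutral so that the Z-hydroxy enoate should not lactonise and the C–B bond should survive; 20 is used at once.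

Step 12
Reactants: 20 (4aR,5R,6R,8aS)-4a,5-dimethyl-1-oxo-3-(prop-1-en-2-yl)-2-(4,4,5,5-tetramethyl-1,3,2-dioxaborolan-2-yl)-1,4,4a,5,6,7,8,8a-octahydronaphthalen-6-yl (2Z)-4-hydroxy-3-methylbut-2-enoate; 21 angelic acid, (2Z)-2-methylbut-2-enoic acid
Product: 22 (4aR,5R,6R,8aS)-4a,5-dimethyl-1-oxo-3-(prop-1-en-2-yl)-2-(4,4,5,5-tetramethyl-1,3,2-dioxaborolan-2-yl)-1,4,4a,5,6,7,8,8a-octahydronaphthalen-6-yl (2Z)-3-methyl-4-{[(2Z)-2-methylbut-2-enoyl]oxy}but-2-enoate
Conditions: PPh3, DIAD, THF, 0 °C → 25 °C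
Reagents that add atoms: none
Why: Mitsunobu esterification: the angelate anion displaces the activated primary allylic oxygen by SN2, so the acid is never an acyl electrophile and should keep its Z geometry, and the enoate geometry is untouched.

Step 13
Reactants: 22 (4aR,5R,6R,8aS)-4a,5-dimethyl-1-oxo-3-(prop-1-en-2-yl)-2-(4,4,5,5-tetramethyl-1,3,2-dioxaborolan-2-yl)-1,4,4a,5,6,7,8,8a-octahydronaphthalen-6-yl (2Z)-3-methyl-4-{[(2Z)-2-methylbut-2-enoyl]oxy}but-2-enoate
Product: 24 (1R,2R,8aR)-5-hydroxy-1,8a-dimethyl-6-oxo-7-(propan-2-ylidene)-1,2,3,4,6,7,8,8a-octahydronaphthalen-2-yl (2Z)-3-methyl-4-{[(2Z)-2-methylbut-2-enoyl]oxy}but-2-enoate (CNP0228871.1), via dienol pinacol borate 23 (not isolated)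
Conditions: Me3NO (anhydrous, 3 equiv), THF, 25–40 °C; then pH 7 phosphate buffer
Reagents that add atoms: trimethylamine N-oxide, C[N+](C)(C)[O-]
Why: Amine N-oxide oxidation of the alkenyl C–B bond (1,2-shift of carbon from boron to oxygen) gives the dienol borate, and its hydrolysis followed by amine-mediated proton shifts (γ-protonation of the dienol to the isopropylidene ketone, enolisation of C9 towards C10) should give the hydrogen-bonded diosphenol tautomer of the target under neutral conditions that spare both unsaturated esters.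

Compound list
1 | 2-methylcyclohex-2-en-1-one | CC1=CCCCC1=O | starting material
2 | lithium 6-methylcyclohexa-1,5-dien-1-olate | [Li+].CC1=CCCC=C1[O-] | intermediate (not isolated)
3 | 6-methylcyclohexa-1,5-dien-1-yl trifluoromethanesulfonate | CC1=CCCC=C1OS(=O)(=O)C(F)(F)F | intermediate
4 | 2,3-dimethylcyclohexa-1,3-diene | CC1=CCCC=C1C | intermediate
5 | [(1R,2S)-2,3-dimethylcyclohex-3-en-1-yl](isopinocampheyl)borane, isopinocampheyl group from (−)-α-pinene | C[C@@H]1[C@@H](B[C@@H]2CCC=C(C)[C@H]2C)C[C@H]2C[C@@H]1C2(C)C | intermediate (not isolated)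
6 | (1R,2R)-2,3-dimethylcyclohex-3-en-1-ol | O[C@@H]1CCC=C(C)[C@H]1C | intermediate
7 | tert-butyldimethyl(prop-2-yn-1-yloxy)silane | C#CCO[Si](C)(C)C(C)(C)C | starting material
8 | lithium 3-[(tert-butyldimethylsilyl)oxy]prop-1-yn-1-ide | [Li+].[C-]#CCO[Si](C)(C)C(C)(C)C | intermediate (not isolated)
9 | 4-[(tert-butyldimethylsilyl)oxy]but-2-ynoic acid | CC(C)(C)[Si](C)(C)OCC#CC(=O)O | intermediate
10 | (1R,2R)-2,3-dimethylcyclohex-3-en-1-yl 4-[(tert-butyldimethylsilyl)oxy]but-2-ynoate | CC(C)(C)[Si](C)(C)OCC#CC(=O)O[C@@H]1CCC=C(C)[C@H]1C | intermediate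
11 | lithium methyl(alkenyl)cuprate from 10, copper at C2 of the enoate and cis to the new C3 methyl | [Li+].C[Cu-]/C(C(=O)O[C@@H]1CCC=C(C)[C@H]1C)=C(\C)CO[Si](C)(C)C(C)(C)C | intermediate (not isolated)
12 | (1R,2R)-2,3-dimethylcyclohex-3-en-1-yl (2Z)-4-[(tert-butyldimethylsilyl)oxy]-3-methylbut-2-enoate | CC(C)(C)[Si](C)(C)OC/C(C)=C\C(=O)O[C@@H]1CCC=C(C)[C@H]1C | intermediate
13 | (1R,2R,3R,6S)-8,8-dichloro-1,2-dimethyl-7-oxobicyclo[4.2.0]octan-3-yl (2Z)-4-[(tert-butyldimethylsilyl)oxy]-3-methylbut-2-enoate (cis-fused; CCl2 on C5, cis to the ester oxygen, trans to the C4 methyl) | CC(C)(C)[Si](C)(C)OC/C(C)=C\C(=O)O[C@@H]1CC[C@@H]2C(=O)C(Cl)(Cl)[C@]2(C)[C@H]1C | intermediate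
14 | (1R,2R,3R,6S)-1,2-dimethyl-7-oxobicyclo[4.2.0]octan-3-yl (2Z)-4-[(tert-butyldimethylsilyl)oxy]-3-methylbut-2-enoate | CC(C)(C)[Si](C)(C)OC/C(C)=C\C(=O)O[C@@H]1CC[C@@H]2C(=O)C[C@]2(C)[C@H]1C | intermediate
15 | 2-methylbut-1-en-3-yne | CC(=C)C#C | starting material
16 | lithium 3-methylbut-3-en-1-yn-1-ide | [Li+].[C-]#CC(C)=C | intermediate (not isolated)
17 | lithium isopropoxy(3-methylbut-3-en-1-yn-1-yl)(pinacolato)borate | [Li+].CC(=C)C#C[B-]1(OC(C)C)OC(C)(C)C(C)(C)O1 | intermediate (not isolated)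
18 | 4,4,5,5-tetramethyl-2-(3-methylbut-3-en-1-yn-1-yl)-1,3,2-dioxaborolane | CC(=C)C#CB1OC(C)(C)C(C)(C)O1 | intermediate
19 | (4aR,5R,6R,8aS)-4a,5-dimethyl-1-oxo-3-(prop-1-en-2-yl)-2-(4,4,5,5-tetramethyl-1,3,2-dioxaborolan-2-yl)-1,4,4a,5,6,7,8,8a-octahydronaphthalen-6-yl (2Z)-4-[(tert-butyldimethylsilyl)oxy]-3-methylbut-2-enoate | CC(C)(C)[Si](C)(C)OC/C(C)=C\C(=O)O[C@@H]1CC[C@@H]2C(=O)C(B3OC(C)(C)C(C)(C)O3)=C(C(C)=C)C[C@]2(C)[C@H]1C | intermediate
20 | same ring system as 19, (2Z)-4-hydroxy-3-methylbut-2-enoate ester | OC/C(C)=C\C(=O)O[C@@H]1CC[C@@H]2C(=O)C(B3OC(C)(C)C(C)(C)O3)=C(C(C)=C)C[C@]2(C)[C@H]1C | intermediate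
21 | angelic acid, (2Z)-2-methylbut-2-enoic acid | C/C=C(/C)C(=O)O | starting material
22 | same ring system as 19, (2Z)-3-methyl-4-{[(2Z)-2-methylbut-2-enoyl]oxy}but-2-enoate ester | C/C=C(/C)C(=O)OC/C(C)=C\C(=O)O[C@@H]1CC[C@@H]2C(=O)C(B3OC(C)(C)C(C)(C)O3)=C(C(C)=C)C[C@]2(C)[C@H]1C | intermediate
23 | dienol borate of 22: C8–O–B(pinacolato) in place of C8–B | C/C=C(/C)C(=O)OC/C(C)=C\C(=O)O[C@@H]1CC[C@@H]2C(=O)C(OB3OC(C)(C)C(C)(C)O3)=C(C(C)=C)C[C@]2(C)[C@H]1C | intermediate (not isolated)
24 | (1R,2R,8aR)-5-hydroxy-1,8a-dimethyl-6-oxo-7-(propan-2-ylidene)-1,2,3,4,6,7,8,8a-octahydronaphthalen-2-yl (2Z)-3-methyl-4-{[(2Z)-2-methylbut-2-enoyl]oxy}but-2-enoate | C/C=C(/C)C(=O)OC/C(C)=C\C(=O)O[C@@H]1CCC2=C(O)C(=O)C(=C(C)C)C[C@]2(C)[C@H]1C | target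

Total step count: 13. Longest linear sequence: 11 steps (1, 2, 3, 5, 6, 7, 8, 10, 11, 12, 13); steps 4 and 9 are side branches.

Steps most likely to fail

Step 10. The alkyne may insert with the opposite orientation (boronate on the nickel-bound carbon), the enyne may oligomerise on nickel, or the C9–C10 bond may be cleaved instead of C9–C6. The fallback makes the same two bonds in two separate known operations, sets out from 14 and comes back at 24. Cyclobutanone 14 is treated with 3-methylbuta-1,2-dien-1-yllithium (from 3-methylbuta-1,2-diene and n-BuLi, THF, −78 °C) to give the tertiary allenyl cyclobutanol F1 (C8–C9 bond). With [Rh(OH)(cod)]2 and BINAP in toluene at 100 °C the rhodium alkoxide should undergo β-carbon elimination and the alkylrhodium should add in conjugate fashion to the allenyl ketone (C6–C7 bond), giving after isomerisation the 7-isopropyl enone F2. Autoxidation of its extended dienolate at C8 (KOtBu, O2, THF/t-BuOH, −20 °C) should give the silyl-protected diosphenol F3, and HF·pyridine the hydroxy diosphenol F4. Mitsunobu esterification of F4 with angelic acid 21, far more acidic than the enol, then gives 24.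

Step 7. Facial selectivity may be poor because the bulky CCl2 terminus must bond to C5 on the face that also carries the C3 ester oxygen. The fallback sets out from 12 and comes back at 14. Alkene 12 is treated with the parent keteniminium salt (N,N-dimethylacetamide, Tf2O, 2,4,6-collidine, 1,2-dichloroethane, reflux). Its iminium carbon bonds to C10 and its unsubstituted CH2 terminus to C5, so the selectivity should rest on the allylic C4 methyl alone. The cyclobutaniminium triflate F5 is hydrolysed with aqueous NaHCO3 directly to 14, which also makes the dechlorination unnecessary.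

Step 3. Enantioselection by the chiral borane may be incomplete, as this reagent class is known to be only moderately selective with simple 1-methylcycloalkenes, and a second hydroboration of the remaining alkene may compete. The fallback replaces reagent control by resolution, sets out from 4 and comes back at 6. Diene 4 is hydroborated with 9-BBN (THF, 0 °C; then NaOH, H2O2) to the racemic trans-alcohol F6. Lipase-catalysed acetylation (Candida antarctica lipase B, vinyl acetate, MTBE, 25 °C) should acylate the (1R)-enantiomer faster, by the empirical size rule for secondary alcohols. The (1R,2R)-acetate F7 is separated from the unreacted (1S,2S)-alcohol and methanolysed (K2CO3, MeOH) to 6.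

Further compounds
F1 | step 10 | (1R,2R,3R,6S)-7-hydroxy-1,2-dimethyl-7-(3-methylbuta-1,2-dien-1-yl)bicyclo[4.2.0]octan-3-yl (2Z)-4-[(tert-butyldimethylsilyl)oxy]-3-methylbut-2-enoate, carbinol configuration immaterial | CC(C)(C)[Si](C)(C)OC/C(C)=C\C(=O)O[C@@H]1CC[C@@H]2C(O)(C=C=C(C)C)C[C@]2(C)[C@H]1C
F2 | step 10 | (4aR,5R,6R,8aS)-4a,5-dimethyl-1-oxo-3-(propan-2-yl)-1,4,4a,5,6,7,8,8a-octahydronaphthalen-6-yl (2Z)-4-[(tert-butyldimethylsilyl)oxy]-3-methylbut-2-enoate | CC(C)(C)[Si](C)(C)OC/C(C)=C\C(=O)O[C@@H]1CC[C@@H]2C(=O)C=C(C(C)C)C[C@]2(C)[C@H]1C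
F3 | step 10 | (1R,2R,8aR)-5-hydroxy-1,8a-dimethyl-6-oxo-7-(propan-2-ylidene)-1,2,3,4,6,7,8,8a-octahydronaphthalen-2-yl (2Z)-4-[(tert-butyldimethylsilyl)oxy]-3-methylbut-2-enoate | CC(C)(C)[Si](C)(C)OC/C(C)=C\C(=O)O[C@@H]1CCC2=C(O)C(=O)C(=C(C)C)C[C@]2(C)[C@H]1C
F4 | step 10 | (1R,2R,8aR)-5-hydroxy-1,8a-dimethyl-6-oxo-7-(propan-2-ylidene)-1,2,3,4,6,7,8,8a-octahydronaphthalen-2-yl (2Z)-4-hydroxy-3-methylbut-2-enoate | OC/C(C)=C\C(=O)O[C@@H]1CCC2=C(O)C(=O)C(=C(C)C)C[C@]2(C)[C@H]1C
F5 | step 7 | N-[(1S,2R,3R,6S)-3-{[(2Z)-4-[(tert-butyldimethylsilyl)oxy]-3-methylbut-2-enoyl]oxy}-1,2-dimethylbicyclo[4.2.0]octan-7-ylidene]-N-methylmethanaminium trifluoromethanesulfonate | CC(C)(C)[Si](C)(C)OC/C(C)=C\C(=O)O[C@@H]1CC[C@@H]2C(=[N+](C)C)C[C@]2(C)[C@H]1C.[O-]S(=O)(=O)C(F)(F)F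
F6 | step 3 | racemic trans-2,3-dimethylcyclohex-3-en-1-ol (both enantiomers) | O[C@@H]1CCC=C(C)[C@H]1C.O[C@H]1CCC=C(C)[C@@H]1C
F7 | step 3 | (1R,2R)-2,3-dimethylcyclohex-3-en-1-yl acetate | CC(=O)O[C@@H]1CCC=C(C)[C@H]1C
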